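**Retrosynthetic overview**
- Feature: the pyridone ring (N1–C2–C3–C4–C4a–C8a) is the pyrrole ring of an indole plus one carbon. C3 sits between the pentadecyl-bearing C2 and C4, and the C4 carbonyl oxygen is the enol oxygen of an indoxyl.
- Target 13 ⇐ 3-chloroquinolone 12 by hydrogenolysis of the C3–Cl bond.
- 12 ⇐ 3-siloxyindole 8 + CCl2: one carbon is inserted into the indole C2–C3 bond, forming C2–C3 and C3–C4 of the quinolone.
- 8 ⇐ 3-bromoindole 5 ⇐ 2-pentadecylindole 4 ⇐ 1-methylindole 1 + 1-bromopentadecane 2.
- Ring order: the benzene and pyrrole rings come with 1; the six-membered pyridone ring is made from the pyrrole ring in step 4.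

Key step: step 4

Remark: bis(trimethylsilyl) peroxide is taken as a purchasable reagent. Silyl enol ether 8 is assumed to be too sensitive to air and moisture for chromatography and is carried crude, under argon, into step 4.

**Step 1**
Reactants: 1 1-methylindole; 2 1-bromopentadecane
Product: 4 1-methyl-2-pentadecylindole, via 2-lithio-1-methylindole 3 (not isolated)
Conditions: n-BuLi, TMEDA, THF, 0 °C → rt; then 2, −78 °C → rt
Reagents that add atoms: 1-bromopentadecane (2), CCCCCCCCCCCCCCCBr
Why: C2–H next to nitrogen is the most acidic ring proton of an N-alkylindole, so directed lithiation followed by SN2 alkylation of the aryllithium with a primary bromide should place the chain at C2.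

**Step 2**
Reactants: 4 1-methyl-2-pentadecylindole
Product: 5 3-bromo-1-methyl-2-pentadecylindole
Conditions: NBS, THF, −78 → 0 °C, dark
Reagents that add atoms: N-bromosuccinimide, O=C1CCC(=O)N1Br
Why: Electrophilic aromatic bromination should go to C3, the most nucleophilic and the only free position of the pyrrole ring in a 1,2-dialkylindole.

**Step 3**
Reactants: 5 3-bromo-1-methyl-2-pentadecylindole; 6 bis(trimethylsilyl) peroxide
Product: 8 1-methyl-2-pentadecyl-3-(trimethylsilyloxy)indole, via 3-lithio-1-methyl-2-pentadecylindole 7 (not isolated)
Conditions: t-BuLi (2 equiv), THF, −78 °C; then 6, −78 → 0 °C; cold pentane/aq. NaHCO3 work-up under Ar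
Reagents that add atoms: bis(trimethylsilyl) peroxide (6), C[Si](C)(C)OO[Si](C)(C)C
Why: Bromine–lithium exchange at −78 °C should outrun deprotonation of the side-chain CH2, and the aryllithium then attacks a peroxide oxygen with loss of Me3SiO−, the known electrophilic oxygenation of aryl and vinyl lithium reagents that gives the O-silyl ether directly.

**Step 4**
Reactants: 8 1-methyl-2-pentadecyl-3-(trimethylsilyloxy)indole; 9 sodium trichloroacetate
Product: 12 3-chloro-1-methyl-2-pentadecyl-4(1H)-quinolone, via dichlorocyclopropane adduct 10 (not isolated), via 3-chloro-4-siloxyquinolinium chloride 11 (not isolated)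
Conditions: Cl3CCO2Na (4 equiv, dried), DME, reflux (85 °C), Ar; then aq. NaHCO3
Reagents that add atoms: sodium trichloroacetate (9), [Na+].[O-]C(=O)C(Cl)(Cl)Cl (delivers CCl2)
Why: Proposed new method: thermal decarboxylation of Cl3CCO2Na releases dichlorocarbene without added base, and this electrophilic carbene should add in a [2+1] fashion to the C2–C3 double bond of 8, which carries both the nitrogen lone pair and the siloxy oxygen as donors, to give the cis-fused dichlorocyclopropane 10. Ionisation of the chlorine lying over the five-membered ring, together with disrotatory opening of the former indole C2–C3 bond (cyclopropyl-to-allyl cation electrocyclic opening, pushed by N1 and the siloxy oxygen), should give the aromatic 3-chloro-4-siloxyquinolinium chloride 11, from which chloride removes the Me3Si group to leave quinolone 12. The six-membered pyridone ring is therefore closed by ring expansion and not by a cyclisation: the carbene addition forms the C2–C3 and C3–C4 bonds (quinolone numbering) and the electrocyclic opening breaks the old indole C2–C3 bond. The closest known reactions are the Ciamician–Dennstedt halocarbene expansion of indoles to 3-haloquinolines and the dihalocarbene expansion of cyclic silyl enol ethers to 2-halo-enones. No stereocentre remains in 12, so the two racemic centres of 10 are of no consequence. The step needs cyclopropanation to win over C-dichloromethylation at C2 (which would give a 2,2-disubstituted indoxyl) and over desilylation by the trichloromethyl anion; the base-free carbene source should keep the silyl enol ether intact, and the push from nitrogen should make opening of 10 fast once it has formed.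

**Step 5**
Reactants: 12 3-chloro-1-methyl-2-pentadecyl-4(1H)-quinolone
Product: 13 1-methyl-2-pentadecyl-4(1H)-quinolone
Conditions: H2 (1 atm), Pd/C (10% palladium on carbon), Et3N, MeOH–THF, rt
Reagents that add atoms: none
Why: Palladium-catalysed hydrogenolysis of an sp2 C–Cl bond with an amine to take up HCl (hydrodechlorination) should remove the chlorine, while the vinylogous amide ring is not expected to be reduced under these mild conditions.

**Compound list**
1 | 1-methylindole | Cn1ccc2ccccc21 | starting material
2 | 1-bromopentadecane | CCCCCCCCCCCCCCCBr | starting material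
3 | 2-lithio-1-methylindole | [Li]c1cc2ccccc2n1C | intermediate
4 | 1-methyl-2-pentadecylindole | CCCCCCCCCCCCCCCc1cc2ccccc2n1C | intermediate
5 | 3-bromo-1-methyl-2-pentadecylindole | CCCCCCCCCCCCCCCc1c(Br)c2ccccc2n1C | intermediate
6 | bis(trimethylsilyl) peroxide | C[Si](C)(C)OO[Si](C)(C)C | starting material
7 | 3-lithio-1-methyl-2-pentadecylindole | CCCCCCCCCCCCCCCc1c([Li])c2ccccc2n1C | intermediate
8 | 1-methyl-2-pentadecyl-3-(trimethylsilyloxy)indole | CCCCCCCCCCCCCCCc1c(O[Si](C)(C)C)c2ccccc2n1C | intermediate
9 | sodium trichloroacetate | [Na+].[O-]C(=O)C(Cl)(Cl)Cl | starting material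
10 | 1,1-dichloro-2-methyl-1a-pentadecyl-6b-(trimethylsilyloxy)-1,1a,2,6b-tetrahydrocyclopropa[b]indole (racemic, cis-fused) | CCCCCCCCCCCCCCCC12N(C)c3ccccc3C1(O[Si](C)(C)C)C2(Cl)Cl | intermediate
11 | 3-chloro-1-methyl-2-pentadecyl-4-(trimethylsilyloxy)quinolinium chloride | CCCCCCCCCCCCCCCc1c(Cl)c(O[Si](C)(C)C)c2ccccc2[n+]1C.[Cl-] | intermediate
12 | 3-chloro-1-methyl-2-pentadecyl-4(1H)-quinolone | CCCCCCCCCCCCCCCc1c(Cl)c(=O)c2ccccc2n1C | intermediate
13 | 1-methyl-2-pentadecyl-4(1H)-quinolone | CCCCCCCCCCCCCCCc1cc(=O)c2ccccc2n1C | target

**Step count**
Total steps: 5. Longest linear sequence: 5 steps (from 1-methylindole).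

**Steps most likely to fail**

1. Step 4 (proposed new method). The carbene precursor may be used up by attack of the trichloromethyl anion at silicon, or the carbene may be trapped at C2 alone without ring closure, so that no ring expansion takes place. The fallback uses known chemistry, sets out from 2 and comes back at 13. Bromide 2 is converted with Mg in THF into pentadecylmagnesium bromide F1, which is acylated with N-methoxy-N-methylacetamide to give heptadecan-2-one F2. Kinetic deprotonation with LiN(iPr)2 in THF at −78 °C gives the terminal lithium enolate F3. C-acylation of F3 by N-methylisatoic anhydride, with loss of CO2, gives 1-[2-(methylamino)phenyl]octadecane-1,3-dione F4, which should cyclise with loss of water on work-up to 13.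

2. Step 3. The aryllithium may attack silicon instead of oxygen (C-silylation), may be quenched by proton transfer from the side-chain CH2, or the silyl ether may be hydrolysed and air-oxidised during isolation. The fallback sets out from 4 and comes back at 8. C3–H acetoxylation of 4 with PhI(OAc)2 and catalytic Pd(OAc)2 (divalent palladium) in MeCN gives the stable indoxyl acetate 3-acetoxy-1-methyl-2-pentadecylindole F5. Cleavage of this enol acetate with MeLi (2 equiv) in THF at 0 °C gives lithium 1-methyl-2-pentadecylindol-3-olate F6, which is O-silylated in the same flask with Me3SiCl to give 8 without the free indoxyl ever being handled.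

3. Step 5. Cleavage of the C–Cl bond on the electron-rich vinylogous amide carbon may be slow, and forcing the hydrogenation may begin to saturate the pyridone ring. The fallback sets out from 8 and comes back at 13, changing the halogen that has to be removed. Dibromocarbene (CHBr3, KOtBu, pentane, −30 °C → rt) should give the dibromocyclopropane adduct F7, which should open as in step 4 through 3-bromo-1-methyl-2-pentadecyl-4-(trimethylsilyloxy)quinolinium bromide F8 to 3-bromo-1-methyl-2-pentadecyl-4(1H)-quinolone F9. The weaker C–Br bond of F9 should then be hydrogenolysed under mild conditions (H2, Pd/C, Et3N, rt) to give 13.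

**Further compounds**
F1 | step 4 | pentadecylmagnesium bromide | CCCCCCCCCCCCCCC[Mg]Br
F2 | step 4 | heptadecan-2-one | CCCCCCCCCCCCCCCC(C)=O
F3 | step 4 | lithium heptadec-1-en-2-olate | CCCCCCCCCCCCCCCC(=C)O[Li]
F4 | step 4 | 1-[2-(methylamino)phenyl]octadecane-1,3-dione | CCCCCCCCCCCCCCCC(=O)CC(=O)c1ccccc1NC
F5 | step 3 | 3-acetoxy-1-methyl-2-pentadecylindole | CCCCCCCCCCCCCCCc1c(OC(C)=O)c2ccccc2n1C
F6 | step 3 | lithium 1-methyl-2-pentadecylindol-3-olate | CCCCCCCCCCCCCCCc1c(O[Li])c2ccccc2n1C
F7 | step 5 | 1,1-dibromo-2-methyl-1a-pentadecyl-6b-(trimethylsilyloxy)-1,1a,2,6b-tetrahydrocyclopropa[b]indole (racemic, cis-fused) | CCCCCCCCCCCCCCCC12N(C)c3ccccc3C1(O[Si](C)(C)C)C2(Br)Br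
F8 | step 5 | 3-bromo-1-methyl-2-pentadecyl-4-(trimethylsilyloxy)quinolinium bromide | CCCCCCCCCCCCCCCc1c(Br)c(O[Si](C)(C)C)c2ccccc2[n+]1C.[Br-]
F9 | step 5 | 3-bromo-1-methyl-2-pentadecyl-4(1H)-quinolone | CCCCCCCCCCCCCCCc1c(Br)c(=O)c2ccccc2n1C
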